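**Plan**

Rings: A = para-phenylene, B = the 2-aryloxy-3-hydroxyphenyl ring, C = the catechol ring, D = the ortho-phenylene.
Retrosynthetic cuts, in order: the three O–CH3 bonds; the CH2–CH2 bond between ring C and ring D (back to CH2–SO2–CH2 of an 18-membered cyclic dibenzyl sulfone); the two benzylic C–S bonds; the ring B–O–ring D ether; the ring A/ring B ethano bridge (as a stilbene); the ring A–O–ring C ether.
Enabling feature: the ethano bridge between ring C and ring D joins two primary benzylic carbons, which is exactly what SO2 loss from a dibenzyl sulfone followed by radical recombination delivers.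
Forward: the chain is joined C–A, then A–B (Wittig, hydrogenation), then B–D; the only ring closure is the 18-membered sulfide, which is oxidised and then contracted to the 17-membered ring.
Stereochemistry: none to set; the target has no stereocentre and the stilbene geometry is erased by hydrogenation.

Key step: step 11

Assumption: compounds 1, 2, 6 and 10 are taken as purchasable. The macrocycles are treated as conformationally mobile (no stable atropisomers), so SMILES carry no stereodescriptors. For the E/Z mixtures (8, F1) the alkene geometry is left open.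

**Step 1**
Reactants: 1 methyl 3-hydroxy-4,5-dimethoxybenzoate; 2 4-fluorobenzaldehyde
Product: 3 methyl 3-(4-formylphenoxy)-4,5-dimethoxybenzoate
Conditions: K2CO3, DMA, 140 °C
Reagents that add atoms: none
Why: Nucleophilic aromatic substitution (SNAr) in which the phenoxide of 1 displaces the fluoride activated by the para formyl group, a standard diaryl ether construction that leaves the ring A aldehyde and the ring C ester at different oxidation levels.

**Step 2**
Reactants: 3 methyl 3-(4-formylphenoxy)-4,5-dimethoxybenzoate
Product: 4 methyl 3-[4-(hydroxymethyl)phenoxy]-4,5-dimethoxybenzoate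
Conditions: NaBH4, MeOH/THF, 0 °C
Reagents that add atoms: none
Why: Borohydride reduction should take the aryl aldehyde to the benzylic alcohol chemoselectively, since a methyl benzoate is inert to NaBH4 at this temperature.

**Step 3**
Reactants: 4 methyl 3-[4-(hydroxymethyl)phenoxy]-4,5-dimethoxybenzoate
Product: 5 {4-[2,3-dimethoxy-5-(methoxycarbonyl)phenoxy]benzyl}triphenylphosphonium bromide
Conditions: PPh3·HBr, MeCN, reflux
Reagents that add atoms: triphenylphosphine hydrobromide, [Br-].c1ccc(cc1)[PH+](c1ccccc1)c1ccccc1
Why: Direct phosphonium salt formation from a benzylic alcohol, in which the protonated para-aryloxybenzyl alcohol ionises readily and is captured by PPh3, saving a separate bromination.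

**Step 4**
Reactants: 5 {4-[2,3-dimethoxy-5-(methoxycarbonyl)phenoxy]benzyl}triphenylphosphonium bromide; 6 2-(benzyloxy)-3-methoxybenzaldehyde
Product: 8 methyl 3-{4-[2-(2-benzyloxy-3-methoxyphenyl)ethenyl]phenoxy}-4,5-dimethoxybenzoate (E/Z mixture), via phosphonium ylide 7 (not isolated)
Conditions: K2CO3, 18-crown-6 (cat.), CH2Cl2, reflux
Reagents that add atoms: none
Why: Wittig olefination of a semi-stabilised benzylic ylide under solid–liquid phase-transfer conditions that spare the methyl ester; the E/Z outcome is irrelevant because the alkene is saturated in the next step.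

**Step 5**
Reactants: 8 methyl 3-{4-[2-(2-benzyloxy-3-methoxyphenyl)ethenyl]phenoxy}-4,5-dimethoxybenzoate (E/Z mixture)
Product: 9 methyl 3-{4-[2-(2-hydroxy-3-methoxyphenyl)ethyl]phenoxy}-4,5-dimethoxybenzoate
Conditions: H2 (1 atm), 10% Pd/C, EtOAc/MeOH, rt
Reagents that add atoms: none
Why: Catalytic hydrogenation should saturate the stilbene and hydrogenolyse the benzyl ether in one operation, unveiling the single free phenol (ring B) while the ester, diaryl ether and methyl ethers stay intact.

**Step 6**
Reactants: 9 methyl 3-{4-[2-(2-hydroxy-3-methoxyphenyl)ethyl]phenoxy}-4,5-dimethoxybenzoate; 10 2-fluorobenzaldehyde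
Product: 11 methyl 3-(4-{2-[2-(2-formylphenoxy)-3-methoxyphenyl]ethyl}phenoxy)-4,5-dimethoxybenzoate
Conditions: Cs2CO3, DMA (dry), 130 °C
Reagents that add atoms: none
Why: SNAr of the cesium phenoxide on the fluoride activated by the ortho formyl group forms the ring B–O–ring D ether; the phenol is the only nucleophile present and cesium is chosen to offset its two ortho substituents.

**Step 7**
Reactants: 11 methyl 3-(4-{2-[2-(2-formylphenoxy)-3-methoxyphenyl]ethyl}phenoxy)-4,5-dimethoxybenzoate
Product: 12 [3-(4-{2-[2-(2-(hydroxymethyl)phenoxy)-3-methoxyphenyl]ethyl}phenoxy)-4,5-dimethoxyphenyl]methanol (the diol)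
Conditions: LiAlH4, THF, 0 °C → rt
Reagents that add atoms: none
Why: Hydride reduction with LiAlH4 should bring the ring C ester and the ring D aldehyde to the same benzylic alcohol level in one step.

**Step 8**
Reactants: 12 the diol
Product: 13 5-(bromomethyl)-1-(4-{2-[2-(2-(bromomethyl)phenoxy)-3-methoxyphenyl]ethyl}phenoxy)-2,3-dimethoxybenzene (the open bis(benzyl bromide))
Conditions: PBr3, CH2Cl2, 0 °C; used crude
Reagents that add atoms: phosphorus tribromide, BrP(Br)Br
Why: Conversion of benzylic alcohols to bromides by PBr3 (bromide displacement on the phosphite esters) is routine for alkoxy-substituted benzyl alcohols and does not touch aryl ethers.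

**Step 9**
Reactants: 13 the open bis(benzyl bromide)
Product: 15 18-membered cyclic dibenzyl sulfide (ring C–CH2–S–CH2–ring D; tri-O-methyl), via bromo thiolate 14 (not isolated)
Conditions: Na2S/Al2O3, CH2Cl2/EtOH (10:1), rt, slow addition at high dilution
Reagents that add atoms: sodium sulfide, [Na+].[Na+].[S-2]
Why: Double SN2 thioetherification, in which sulfide displaces one benzylic bromide (drawn for the less hindered ring C terminus) and the resulting thiolate closes the 18-membered ring on the other, a standard thiacyclophane macrocyclisation favoured by dilution and the soft, highly nucleophilic thiolate.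

**Step 10**
Reactants: 15 18-membered cyclic dibenzyl sulfide
Product: 17 18-membered cyclic dibenzyl sulfone (tri-O-methyl), via cyclic sulfoxide 16 (not isolated)
Conditions: mCPBA (2.2 equiv), CH2Cl2, 0 °C → rt
Reagents that add atoms: 3-chloroperoxybenzoic acid (mCPBA), OOC(=O)c1cccc(Cl)c1
Why: Stepwise peracid S-oxidation (sulfide to sulfoxide to sulfone) is much faster than any oxidation of the alkoxy arenes, and no other oxidisable group is present.

**Step 11**
Reactants: 17 18-membered cyclic dibenzyl sulfone
Product: 19 tri-O-methyl ether of the target (17-membered macrocycle, ring C–CH2–CH2–ring D), via benzylic diradical 18 (not isolated)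
Conditions: flash vacuum pyrolysis, quartz tube, ca. 600 °C, 0.01 mbar, sublimation from a preheated zone
Reagents that add atoms: none
Why: This is a sulfone pyrolysis, the classical SO2 extrusion route from cyclic dibenzyl sulfones to ethano-bridged cyclophanes: homolysis of one benzylic C–S bond gives a benzyl/sulfonyl radical pair, SO2 is expelled, and the bis(benzylic) diradical 18 recombines to form the CH2–CH2 bond. The 17-membered ring is closed by intramolecular radical–radical coupling of the two chain termini, a contraction of the 18-membered sulfone by one atom, and the low pressure of the gas phase excludes intermolecular coupling. No stereocentre is formed, and both radical carbons are primary benzylic, so no regiochemical question arises. The selectivity required is cleavage of the benzylic C–S bonds in preference to the O–CH3 and diaryl ether bonds; the benzyl–SO2 bonds are the weakest in the molecule and are the only benzylic carbon–heteroatom bonds present. The oven should be run at the lowest temperature that gives complete SO2 loss, to spare the ring C methyl ethers.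

**Step 12**
Reactants: 19 tri-O-methyl ether of the target
Product: 20 CNP0290892.0 (target; the triphenol)
Conditions: BBr3 (excess), CH2Cl2, −78 °C → rt; then H2O
Reagents that add atoms: none
Why: Lewis acid demethylation of aryl methyl ethers with BBr3 should cleave all three O–CH3 bonds, while diaryl ethers, which lack an sp3 carbon for bromide attack, remain intact.

**Compound list**

1 | methyl 3-hydroxy-4,5-dimethoxybenzoate | COC(=O)c1cc(O)c(OC)c(OC)c1 | starting material
2 | 4-fluorobenzaldehyde | O=Cc1ccc(F)cc1 | starting material
3 | methyl 3-(4-formylphenoxy)-4,5-dimethoxybenzoate | COC(=O)c1cc(Oc2ccc(C=O)cc2)c(OC)c(OC)c1 | intermediate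
4 | methyl 3-[4-(hydroxymethyl)phenoxy]-4,5-dimethoxybenzoate | COC(=O)c1cc(Oc2ccc(CO)cc2)c(OC)c(OC)c1 | intermediate
5 | {4-[2,3-dimethoxy-5-(methoxycarbonyl)phenoxy]benzyl}triphenylphosphonium bromide | COC(=O)c1cc(Oc2ccc(C[P+](c3ccccc3)(c3ccccc3)c3ccccc3)cc2)c(OC)c(OC)c1.[Br-] | intermediate
6 | 2-(benzyloxy)-3-methoxybenzaldehyde | COc1cccc(C=O)c1OCc1ccccc1 | starting material
7 | phosphonium ylide of 5, methyl 3-{4-[(triphenylphosphoranylidene)methyl]phenoxy}-4,5-dimethoxybenzoate (not isolated) | COC(=O)c1cc(Oc2ccc(C=P(c3ccccc3)(c3ccccc3)c3ccccc3)cc2)c(OC)c(OC)c1 | intermediate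
8 | methyl 3-{4-[2-(2-benzyloxy-3-methoxyphenyl)ethenyl]phenoxy}-4,5-dimethoxybenzoate (E/Z mixture, geometry left open) | COC(=O)c1cc(Oc2ccc(C=Cc3cccc(OC)c3OCc3ccccc3)cc2)c(OC)c(OC)c1 | intermediate
9 | methyl 3-{4-[2-(2-hydroxy-3-methoxyphenyl)ethyl]phenoxy}-4,5-dimethoxybenzoate | COC(=O)c1cc(Oc2ccc(CCc3cccc(OC)c3O)cc2)c(OC)c(OC)c1 | intermediate
10 | 2-fluorobenzaldehyde | O=Cc1ccccc1F | starting material
11 | methyl 3-(4-{2-[2-(2-formylphenoxy)-3-methoxyphenyl]ethyl}phenoxy)-4,5-dimethoxybenzoate | COC(=O)c1cc(Oc2ccc(CCc3cccc(OC)c3Oc3ccccc3C=O)cc2)c(OC)c(OC)c1 | intermediate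
12 | [3-(4-{2-[2-(2-(hydroxymethyl)phenoxy)-3-methoxyphenyl]ethyl}phenoxy)-4,5-dimethoxyphenyl]methanol (diol) | OCc1cc(Oc2ccc(CCc3cccc(OC)c3Oc3ccccc3CO)cc2)c(OC)c(OC)c1 | intermediate
13 | 5-(bromomethyl)-1-(4-{2-[2-(2-(bromomethyl)phenoxy)-3-methoxyphenyl]ethyl}phenoxy)-2,3-dimethoxybenzene (open bis(benzyl bromide)) | BrCc1cc(Oc2ccc(CCc3cccc(OC)c3Oc3ccccc3CBr)cc2)c(OC)c(OC)c1 | intermediate
14 | bromo thiolate: sodium thiolate at the ring C benzylic carbon, ring D CH2Br still in place (not isolated) | [Na+].[S-]Cc1cc(Oc2ccc(CCc3cccc(OC)c3Oc3ccccc3CBr)cc2)c(OC)c(OC)c1 | intermediate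
15 | 18-membered cyclic dibenzyl sulfide (ring C–CH2–S–CH2–ring D; tri-O-methyl) | COc1cc2cc(c1OC)Oc1ccc(cc1)CCc1cccc(OC)c1Oc1ccccc1CSC2 | intermediate
16 | 18-membered cyclic sulfoxide (racemic at sulfur; not isolated) | COc1cc2cc(c1OC)Oc1ccc(cc1)CCc1cccc(OC)c1Oc1ccccc1CS(=O)C2 | intermediate
17 | 18-membered cyclic dibenzyl sulfone (tri-O-methyl) | COc1cc2cc(c1OC)Oc1ccc(cc1)CCc1cccc(OC)c1Oc1ccccc1CS(=O)(=O)C2 | intermediate
18 | bis(benzylic) diradical formed from 17 by loss of SO2 (not isolated) | COc1cc([CH2])cc(c1OC)Oc1ccc(cc1)CCc1cccc(OC)c1Oc1ccccc1[CH2] | intermediate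
19 | tri-O-methyl ether of the target (17-membered macrocycle) | COc1cc2cc(c1OC)Oc1ccc(cc1)CCc1cccc(OC)c1Oc1ccccc1CC2 | intermediate
20 | CNP0290892.0 | Oc1cc2cc(c1O)Oc1ccc(cc1)CCc1cccc(O)c1Oc1ccccc1CC2 | target

**Step count**

Total steps: 12. Longest linear sequence: 12 (steps 1–12 from compound 1; compounds 2, 6 and 10 enter as purchased partners).

**Steps most likely to fail, with fallbacks**

Step 11 (sulfone pyrolysis). The heavy sulfone may volatilise too slowly and char before it reaches the hot zone. In addition, O–CH3 homolysis at the ring C methoxy groups, or attack of the ring D benzylic radical on ring B, may compete at the temperature needed for C–S cleavage. The fallback sets out from sulfone 17 and forms the same benzylic C–C bond and the same 17-membered ring in solution by a Ramberg–Bäcklund reaction with in situ chlorination (KOH, CCl4, t-BuOH/H2O). α-Chlorination, 1,3-elimination to the episulfone and loss of SO2 should give the ring-contracted cyclic stilbene F1 (ring C–CH=CH–ring D, E/Z mixture). Hydrogenation of F1 (H2, 10% Pd/C, EtOAc) then returns to the route at compound 19.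

Step 9 (sulfide macrocyclisation). Intermolecular alkylation may outrun ring closure and give oligomeric sulfides, and the electron-rich ring C benzylic bromide may be lost to solvolysis. The fallback sets out from dibromide 13 and closes the ring under thermodynamic control through a disulfide. Displacement with KSAc in DMF should give the bis(thioacetate) F2. Methanolysis (K2CO3, degassed MeOH) should give the dithiol F3. Oxidation at high dilution (I2, Et3N, CH2Cl2/MeOH), where thiolate–disulfide exchange corrects oligomers, should give the 19-membered cyclic disulfide F4. Sulfur extrusion from the benzylic disulfide with P(NEt2)3 in hot benzene then contracts F4 to the sulfide, returning to the route at compound 15.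

Step 6 (diaryl ether at ring B). Substitution at a phenoxide flanked by two ortho substituents may be slow enough that decomposition of the fluoroaldehyde under the hot basic conditions takes over. The fallback sets out from phenol 9 and replaces the SNAr by a copper-catalysed Ullmann-type coupling with methyl 2-iodobenzoate (CuI, picolinic acid, K3PO4, DMSO, 90 °C), conditions suited to hindered phenols and ortho-substituted aryl iodides. This should give the diester F5. Reduction of F5 with LiAlH4, the reagent already used in step 7, then returns to the route at diol 12.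

**Further compounds**

F1 | step 11 | 17-membered cyclic stilbene, tri-O-methyl (ring C–CH=CH–ring D; E/Z mixture, geometry left open) | COc1cc2cc(c1OC)Oc1ccc(cc1)CCc1cccc(OC)c1Oc1ccccc1C=C2
F2 | step 9 | open bis(thioacetate) (AcS–CH2 on ring C and on ring D) | CC(=O)SCc1cc(Oc2ccc(CCc3cccc(OC)c3Oc3ccccc3CSC(C)=O)cc2)c(OC)c(OC)c1
F3 | step 9 | open dithiol (HS–CH2 on ring C and on ring D) | SCc1cc(Oc2ccc(CCc3cccc(OC)c3Oc3ccccc3CS)cc2)c(OC)c(OC)c1
F4 | step 9 | 19-membered cyclic disulfide (ring C–CH2–S–S–CH2–ring D; tri-O-methyl) | COc1cc2cc(c1OC)Oc1ccc(cc1)CCc1cccc(OC)c1Oc1ccccc1CSSC2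
F5 | step 6 | methyl 2-(2-{2-[4-(2,3-dimethoxy-5-(methoxycarbonyl)phenoxy)phenyl]ethyl}-6-methoxyphenoxy)benzoate (diester) | COC(=O)c1cc(Oc2ccc(CCc3cccc(OC)c3Oc3ccccc3C(=O)OC)cc2)c(OC)c(OC)c1
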